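**Strategy.** Everything rests on cutting the cyclohexane ring twice, between C5 (acrolein-bearing CH) and C6 (angelate-bearing CH) and between C9 (acetate-bearing CH) and C10 (quaternary methyl/vinyl carbon). C6 and C9 then become the two carbonyl carbons of a trans-lactone four-carbon unit, and C5/C10 the nucleophilic carbons of an acyclic, ocimene-type (S,E)-allylic 1,2-bis(boronate). One pot joins them by intermolecular allylboration, unmasking of C9 by oxidation, and ring-closing allylboration. This closes the carbocycle, sets C5, C6, C9 and C10, and creates the C10 vinyl by allyl transposition. It exploits the 1,4-related oxygenated carbons C6/C9 and the vinyl-bearing C10 next to C5.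

Key step: step 8

Remark on numbering: elemane numbering is used for the target and all ring intermediates. C10 is the quaternary ring carbon (methyl C14, vinyl C1=C2), C9 the CH–OAc carbon, C8 the lactone CH–O carbon, C7 the ring carbon bearing C11, C6 the CH–O-angelate carbon and C5 the CH bearing C4. C11/C12/C13 are the α-methylene lactone carbons (C12 the carbonyl), C3/C4/C15 the acrolein unit. β is the face of the C10 methyl.

Assumptions: lactone 1 and enynol 8 are bought. The chiral imidazolinium sulfonate of step 7 is a known ligand precursor made separately and not counted. Reagents added in sequence to one flask count as one step.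

Step 1
Reactants: 1 (R)-5-(hydroxymethyl)dihydrofuran-2(3H)-one
Product: 2 (R)-5-[(tert-butyldimethylsilyloxy)methyl]dihydrofuran-2(3H)-one
Conditions: TBSCl, imidazole, DMF, rt
Reagents that add atoms: tert-butyldimethylsilyl chloride CC(C)(C)[Si](C)(C)Cl
Why: Imidazole-promoted silylation protects the primary alcohol against the strong base of step 2 and touches no stereocentre.

Step 2
Reactants: 2 (R)-5-[(tert-butyldimethylsilyloxy)methyl]dihydrofuran-2(3H)-one
Product: 4 (R)-5-[(tert-butyldimethylsilyloxy)methyl]furan-2(5H)-one, via α-phenylselanyl lactone 3 (not isolated)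
Conditions: LDA, THF, −78 °C; PhSeBr; then 30% H2O2, pyridine, CH2Cl2, 0 °C
Reagents that add atoms: none
Why: Selenenylation of the kinetic lithium enolate and selenoxide syn-elimination should introduce the ring double bond, while the non-enolisable C5 stereocentre is retained.

Step 3
Reactants: 4 (R)-5-[(tert-butyldimethylsilyloxy)methyl]furan-2(5H)-one
Product: 6 (4S,5R)-5-(hydroxymethyl)-4-vinyldihydrofuran-2(3H)-one, via silylated vinyl lactone 5 (not isolated)
Conditions: vinylmagnesium bromide, CuBr·SMe2 (cat.), THF, −78 °C; then 1 M aq. HCl, THF, rt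
Reagents that add atoms: vinylmagnesium bromide C=C[Mg]Br
Why: Copper-catalysed 1,4-addition should occur anti to the silyloxymethyl group (substrate control by C5), setting the trans C4 centre (future C7), and the acidic work-up removes the silyl ether.

Step 4
Reactants: 6 (4S,5R)-5-(hydroxymethyl)-4-vinyldihydrofuran-2(3H)-one
Product: 7 (2R,3R)-2-(hydroxymethyl)-5-oxotetrahydrofuran-3-carbaldehyde
Conditions: O3, CH2Cl2, −78 °C; then Me2S; used crude
Reagents that add atoms: ozone [O-][O+]=O
Why: Ozonolysis with reductive work-up gives the aldehyde under neutral conditions, so the epimerisable centre α to the formyl group and the β-acyloxy leaving group are not put at risk.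

Step 5
Reactants: 8 (E)-3-methylpent-2-en-4-yn-1-ol
Product: 9 (E)-5-bromo-3-methylpent-3-en-1-yne
Conditions: PBr3, Et2O, −10 °C
Reagents that add atoms: phosphorus tribromide BrP(Br)Br
Why: SN2 conversion of the primary allylic alcohol into the bromide should keep the E geometry.

Step 6
Reactants: 9 (E)-5-bromo-3-methylpent-3-en-1-yne
Product: 10 (E)-3,7-dimethylocta-3,6-dien-1-yne
Conditions: (2-methylprop-1-en-1-yl)magnesium bromide (2.2 equiv), CuI (cat.), THF, −78 to −20 °C
Reagents that add atoms: (2-methylprop-1-en-1-yl)magnesium bromide CC(C)=C[Mg]Br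
Why: Copper-catalysed SN2 coupling at the primary allylic carbon should retain the E-trisubstituted alkene, and the acetylide formed by the first equivalent of Grignard reagent is a non-transferable ligand on copper.

Step 7
Reactants: 10 (E)-3,7-dimethylocta-3,6-dien-1-yne
Product: 12 2,2'-[(2S,3E)-3,7-dimethylocta-3,6-diene-1,2-diyl]bis(4,4,5,5-tetramethyl-1,3,2-dioxaborolane), via dienylboronate 11 (not isolated)
Conditions: B2pin2 (2.1 equiv), MeOH (3 equiv), CuCl (5 mol%), chiral imidazolinium sulfonate (NHC precursor, 5 mol%, enantiomer giving (S)-12), NaOtBu (20 mol%), THF, −15 °C to rt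
Reagents that add atoms: bis(pinacolato)diboron CC1(C)OB(OC1(C)C)B1OC(C)(C)C(C)(C)O1
Why: In this NHC–copper-catalysed double protoboration of a terminal alkyne, syn copper–boron addition and protonation give the (E)-alkenylboronate 11, and a second, enantioselective addition that places copper next to boron sets the C–B stereocentre under control of the chiral carbene ligand.

Step 8
Reactants: 7 (2R,3R)-2-(hydroxymethyl)-5-oxotetrahydrofuran-3-carbaldehyde; 12 2,2'-[(2S,3E)-3,7-dimethylocta-3,6-diene-1,2-diyl]bis(4,4,5,5-tetramethyl-1,3,2-dioxaborolane)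
Product: 16 (3aS,4S,5S,6S,7S,7aR)-4,7-dihydroxy-6-methyl-5-(3-methylbut-2-en-1-yl)-6-vinylhexahydrobenzofuran-2(3H)-one, via mono-allylation borate 13 (not isolated), via C9 aldehyde 14 (not isolated), via cyclised bis(borate) 15 (not isolated)
Conditions: 12 (1.3 equiv), CH2Cl2, rt; then Dess–Martin periodinane (1.2 equiv), 0 °C to rt; aq. NaHCO3 work-up
Reagents that add atoms: none
Why: The secondary allylboronate of 12 adds to the free aldehyde (C6) of 7 through a chair Zimmerman–Traxler transition state with the (E)-prenylmethyl group equatorial and the CH2Bpin group axial, forming C5–C6 and the (Z)-configured primary allylboronate 13; oxidation of the C9 alcohol then gives aldehyde 14, which the tethered allylboronate traps in a 6-exo-trig closure through a fused chair–chair transition state, forming C9–C10 and the C10 vinyl group (15). The closest known reaction type is the tandem double allylboration of 1,4-dicarbonyl compounds with allylic 1,2-bis(boronates), staged here by in-flask oxidation as in intramolecular allylborations of aldehydes unmasked in situ. C5 and C6 are controlled by the (S)-C–B stereocentre of 12 (chirality transfer) and the (E)-alkene, which give the cis C5/C6 relationship on the ring. C9 and the quaternary C10 are controlled by the (Z)-allylboronate geometry and by allylic 1,3-strain at C5, which keeps the side chain equatorial, places the methyl cis to it and the C9 oxygen trans to the methyl. The needed site selectivity (C5 to C6 first, C10 to C9 second) is secured because C9 is still an alcohol during the intermolecular step, so the more electrophilic α-acyloxy aldehyde never competes. Reagent control has to override the anti-Felkin demand at C7, which the axial preference of the α-substituent in this β-methyl allylboronate should provide, and aqueous work-up cleaves both borates to diol 16.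

Step 9
Reactants: 16 (3aS,4S,5S,6S,7S,7aR)-4,7-dihydroxy-6-methyl-5-(3-methylbut-2-en-1-yl)-6-vinylhexahydrobenzofuran-2(3H)-one
Product: 19 α-methylene lactone (11(13)-ene) of diol 16, via Mannich base 17 (not isolated), via ammonium iodide 18 (not isolated)
Conditions: LDA (4 equiv), THF, −78 °C; CH2=NMe2+ I−, −78 to 0 °C; then MeI, MeOH, rt; then NaHCO3, CH2Cl2/H2O, rt
Reagents that add atoms: dimethylmethyleneiminium iodide (Eschenmoser's salt) C=[N+](C)C.[I-]
Why: Mannich reaction of the lactone enolate followed by quaternisation and E1cB loss of trimethylamine should give the α-methylene lactone (C11 becomes sp2), and the enolised lactone is not electrophilic, which should suppress acyl migration to the C6 alkoxide at −78 °C.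

Step 10
Reactants: 19 α-methylene lactone (11(13)-ene) of diol 16
Product: 20 9-O-acetate of 19 (free 6β-OH)
Conditions: Ac2O (1.2 equiv), pyridine, DMAP (cat.), CH2Cl2, 0 °C
Reagents that add atoms: acetic anhydride CC(=O)OC(C)=O
Why: Acetylation should select the C9 hydroxyl because the C6 hydroxyl is axial, syn to the axial C10 methyl and flanked by two substituted carbons.

Step 11
Reactants: 20 9-O-acetate of 19 (free 6β-OH)
Product: 21 9-O-acetyl-6-O-angeloyl derivative (prenyl side chain at C5)
Conditions: angelic acid, 2,4,6-trichlorobenzoyl chloride, Et3N, toluene, rt; then 20, 80 °C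
Reagents that add atoms: angelic acid C/C=C(/C)C(O)=O
Why: Yamaguchi esterification through the mixed 2,4,6-trichlorobenzoic anhydride should acylate the hindered axial C6 hydroxyl without a nucleophilic amine catalyst, which limits Z-to-E isomerisation of the angelate.

Step 12
Reactants: 21 9-O-acetyl-6-O-angeloyl derivative (prenyl side chain at C5)
Product: 23 aldehyde with C5–CH2–CHO side chain, via prenyl epoxide 22 (not isolated)
Conditions: mCPBA, CH2Cl2, 0 °C; then H5IO6, THF/H2O, 0 °C to rt
Reagents that add atoms: 3-chloroperoxybenzoic acid O=C(OO)c1cccc(Cl)c1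
Why: Prilezhaev epoxidation should select the electron-rich trisubstituted alkene over the vinyl group and the three conjugated alkenes, and periodic acid cleaves the epoxide to the aldehyde and acetone.

Step 13
Reactants: 23 aldehyde with C5–CH2–CHO side chain
Product: 24 target CNP0228039.1
Conditions: 37% aq. HCHO, pyrrolidine (10 mol%), propionic acid (10 mol%), iPrOH, 45 °C
Reagents that add atoms: formaldehyde C=O
Why: Amine-catalysed Mannich condensation and elimination (organocatalytic α-methylenation of an aldehyde) should give the 2-substituted acrolein, and the catalytic amine salt avoids stoichiometric amine that would add to the α-methylene lactone.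

**Compound list**

1 | (R)-5-(hydroxymethyl)dihydrofuran-2(3H)-one | OC[C@H]1CCC(=O)O1 | starting material
2 | (R)-5-[(tert-butyldimethylsilyloxy)methyl]dihydrofuran-2(3H)-one | CC(C)(C)[Si](C)(C)OC[C@H]1CCC(=O)O1 | intermediate
3 | (5R)-5-[(tert-butyldimethylsilyloxy)methyl]-3-(phenylselanyl)dihydrofuran-2(3H)-one, C3 epimers | CC(C)(C)[Si](C)(C)OC[C@H]1CC([Se]c2ccccc2)C(=O)O1 | intermediate
4 | (R)-5-[(tert-butyldimethylsilyloxy)methyl]furan-2(5H)-one | CC(C)(C)[Si](C)(C)OC[C@H]1C=CC(=O)O1 | intermediate
5 | (4S,5R)-5-[(tert-butyldimethylsilyloxy)methyl]-4-vinyldihydrofuran-2(3H)-one | CC(C)(C)[Si](C)(C)OC[C@@H]1OC(=O)C[C@H]1C=C | intermediate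
6 | (4S,5R)-5-(hydroxymethyl)-4-vinyldihydrofuran-2(3H)-one | OC[C@@H]1OC(=O)C[C@H]1C=C | intermediate
7 | (2R,3R)-2-(hydroxymethyl)-5-oxotetrahydrofuran-3-carbaldehyde | OC[C@@H]1OC(=O)C[C@H]1C=O | intermediate
8 | (E)-3-methylpent-2-en-4-yn-1-ol | C#C/C(C)=C/CO | starting material
9 | (E)-5-bromo-3-methylpent-3-en-1-yne | C#C/C(C)=C/CBr | intermediate
10 | (E)-3,7-dimethylocta-3,6-dien-1-yne | C#C/C(C)=C/CC=C(C)C | intermediate
11 | 2-[(1E,3E)-3,7-dimethylocta-1,3,6-trien-1-yl]-4,4,5,5-tetramethyl-1,3,2-dioxaborolane | CC(C)=CC/C=C(C)/C=C/B1OC(C)(C)C(C)(C)O1 | intermediate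
12 | 2,2'-[(2S,3E)-3,7-dimethylocta-3,6-diene-1,2-diyl]bis(4,4,5,5-tetramethyl-1,3,2-dioxaborolane) | CC(C)=CC/C=C(C)/[C@@H](B1OC(C)(C)C(C)(C)O1)CB1OC(C)(C)C(C)(C)O1 | intermediate
13 | mono-allylation product: lactone with C9 as CH2OH, (6S)-C6–O–Bpin borate, (5S)-C5 bearing the prenyl group and the (Z)-C10(Me)=C1H–C2H2–Bpin allylboronate | OC[C@@H]1OC(=O)C[C@H]1[C@@H](OB2OC(C)(C)C(C)(C)O2)[C@@H](CC=C(C)C)/C(C)=C\CB3OC(C)(C)C(C)(C)O3 | intermediate
14 | C9 aldehyde of 13 | O=C[C@@H]1OC(=O)C[C@H]1[C@@H](OB2OC(C)(C)C(C)(C)O2)[C@@H](CC=C(C)C)/C(C)=C\CB3OC(C)(C)C(C)(C)O3 | intermediate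
15 | 6,9-bis(O-Bpin) borate of diol 16 | C=C[C@]1(C)[C@H](OB2OC(C)(C)C(C)(C)O2)[C@@H]3OC(=O)C[C@H]3[C@@H](OB4OC(C)(C)C(C)(C)O4)[C@H]1CC=C(C)C | intermediate
16 | (3aS,4S,5S,6S,7S,7aR)-4,7-dihydroxy-6-methyl-5-(3-methylbut-2-en-1-yl)-6-vinylhexahydrobenzofuran-2(3H)-one (6β,9α-diol, trans-fused 8α,12-lactone, 5β-prenyl, 10β-methyl, 10α-vinyl) | C=C[C@]1(C)[C@H](O)[C@@H]2OC(=O)C[C@H]2[C@@H](O)[C@H]1CC=C(C)C | intermediate
17 | C11-(dimethylaminomethyl) lactone (Mannich base) of 16, C11 epimers | C=C[C@]1(C)[C@H](O)[C@@H]2OC(=O)C(CN(C)C)[C@H]2[C@@H](O)[C@H]1CC=C(C)C | intermediate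
18 | trimethylammonium iodide of 17 | C=C[C@]1(C)[C@H](O)[C@@H]2OC(=O)C(C[N+](C)(C)C)[C@H]2[C@@H](O)[C@H]1CC=C(C)C.[I-] | intermediate
19 | α-methylene lactone (11(13)-ene) of diol 16 | C=C[C@]1(C)[C@H](O)[C@@H]2OC(=O)C(=C)[C@H]2[C@@H](O)[C@H]1CC=C(C)C | intermediate
20 | 9-O-acetate of 19 | C=C[C@]1(C)[C@H](OC(C)=O)[C@@H]2OC(=O)C(=C)[C@H]2[C@@H](O)[C@H]1CC=C(C)C | intermediate
21 | 9-O-acetyl-6-O-angeloyl derivative of 19 | C=C[C@]1(C)[C@H](OC(C)=O)[C@@H]2OC(=O)C(=C)[C@H]2[C@@H](OC(=O)/C(C)=C\C)[C@H]1CC=C(C)C | intermediate
22 | epoxide of 21 at the prenyl double bond, epoxide epimers | C=C[C@]1(C)[C@H](OC(C)=O)[C@@H]2OC(=O)C(=C)[C@H]2[C@@H](OC(=O)/C(C)=C\C)[C@H]1CC3OC3(C)C | intermediate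
23 | aldehyde with C5–CH2–CHO side chain (C3 aldehyde, C4 methylene) | C=C[C@]1(C)[C@H](OC(C)=O)[C@@H]2OC(=O)C(=C)[C@H]2[C@@H](OC(=O)/C(C)=C\C)[C@H]1CC=O | intermediate
24 | CNP0228039.1 (9α-acetoxy-6β-angeloyloxy-15-oxo-elema-1,4(15),11(13)-trien-8α,12-olide) | C=C[C@]1(C)[C@H](OC(C)=O)[C@@H]2OC(=O)C(=C)[C@H]2[C@@H](OC(=O)/C(C)=C\C)[C@H]1C(=C)C=O | target

**Step count.** Total: 13 steps. Longest linear sequence: 10 steps (steps 1–4 and 8–13); steps 5–7 form the second branch.

**Steps most likely to fail**

Step 8. Reagent control may be lost in the intermolecular allylboration, because the aldehyde must react through its less favoured anti-Felkin face. The primary allylboronate may also be oxidised or protodeboronated while C9 is unmasked. The fallback splits the event into isolated stages with C9 kept silylated. It sets out from 5, isolated after an NH4Cl quench of step 3. Ozonolysis gives the silyloxy aldehyde F1. Allylboration with 12 and triethanolamine work-up gives the homoallylic alcohol F2, where C6 epimers can be separated. HF·pyridine gives the diol allylboronate F3. TEMPO/PhI(OAc)2 then oxidises only the primary alcohol, the aldehyde cyclises, and aqueous work-up returns the route at 16.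

Step 7. The second copper–boron addition may run with the wrong regiochemistry on the conjugated dienylboronate 11 (geminal or conjugate addition), or with low enantioselectivity. The fallback sets out from 10. Pt(PPh3)4-catalysed cis-diboration of the alkyne with B2pin2 gives the cis-1,2-bis(boryl)triene F4. Rhodium-catalysed enantioselective hydrogenation of this vinyl bis(boronate) ([Rh(nbd)2]BF4, chiral Walphos-type bisphosphine, H2) returns the route at 12.

Step 9. The lactone acyl group may migrate to the cis-disposed C6 alkoxide (translactonisation), and enolisation may be incomplete beside two alkoxides. The fallback sets out from 16. TESOTf and 2,6-lutidine give the bis(triethylsilyl) ether F5. The same enolate Mannich, quaternisation and elimination sequence gives the silylated α-methylene lactone F6. HF·pyridine returns the route at 19.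

Further compounds
F1 | step 8 | (2R,3R)-2-[(tert-butyldimethylsilyloxy)methyl]-5-oxotetrahydrofuran-3-carbaldehyde | CC(C)(C)[Si](C)(C)OC[C@@H]1OC(=O)C[C@H]1C=O
F2 | step 8 | C9-O-TBS homoallylic alcohol with free (6S)-OH and (Z)-allyl-Bpin | CC(C)(C)[Si](C)(C)OC[C@@H]1OC(=O)C[C@H]1[C@@H](O)[C@@H](CC=C(C)C)/C(C)=C\CB1OC(C)(C)C(C)(C)O1
F3 | step 8 | C6,C9-diol with (Z)-allyl-Bpin | OC[C@@H]1OC(=O)C[C@H]1[C@@H](O)[C@@H](CC=C(C)C)/C(C)=C\CB1OC(C)(C)C(C)(C)O1
F4 | step 7 | cis-1,2-bis(pinacolboryl)-(3E)-3,7-dimethylocta-1,3,6-triene | CC(C)=CC/C=C(C)/C(B1OC(C)(C)C(C)(C)O1)=C/B1OC(C)(C)C(C)(C)O1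
F5 | step 9 | 6,9-bis(triethylsilyl) ether of 16 | C=C[C@]1(C)[C@H](O[Si](CC)(CC)CC)[C@@H]2OC(=O)C[C@H]2[C@@H](O[Si](CC)(CC)CC)[C@H]1CC=C(C)C
F6 | step 9 | 6,9-bis(triethylsilyl) ether of 19 | C=C[C@]1(C)[C@H](O[Si](CC)(CC)CC)[C@@H]2OC(=O)C(=C)[C@H]2[C@@H](O[Si](CC)(CC)CC)[C@H]1CC=C(C)C
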